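**Retrosynthetic overview**
1. The target is 2-methoxy-6,7-dimethyl-8-(2,4,5-trimethoxyphenyl)-1,4-naphthoquinone. Quinone ring A is bought intact as 2-methoxy-1,4-benzoquinone, so no late oxidation has to tell it apart from the equally oxidisable trimethoxyphenyl ring C.
2. Ring B is disconnected by a Diels–Alder/dehydrogenation sequence to an (E)-1-aryl-2,3-dimethylbuta-1,3-diene and the unsubstituted C=C of the quinone. The "ortho" orientation puts the aryl group peri to the carbonyl that sits next to C–OMe.
3. The aryl–diene bond (the future biaryl bond) is disconnected to the C-5–H of 1,2,4-trimethoxybenzene and a terminal C–H of 2,3-dimethylbutadiene. This is the proposed new step, a non-directed dehydrogenative C–H dienylation.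
4. Ring order: ring C (bought), ring A (bought), ring B (built last).

Assumption: the SMILES has no stereodescriptor and no stereocentre; the hindered biaryl axis is the only stereogenic element and is unspecified, so the target is made as drawn, racemic about that axis.

**Step 1**
Reactants: 1 1,2,4-trimethoxybenzene; 2 2,3-dimethylbuta-1,3-diene
Product: 3 1-[(1E)-2,3-dimethylbuta-1,3-dien-1-yl]-2,4,5-trimethoxybenzene
Conditions: Pd(OAc)2 (10 mol %), 3-methyl-2-(phenylthio)butanoic acid (12 mol %), PivOH (30 mol %), Ag2CO3 (1.5 equiv), 2 (3 equiv), ClCH2CH2Cl, 70 °C, sealed tube, dark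
Reagents that add atoms: none
Why: Proposed new method: a non-directed dehydrogenative Heck (Fujiwara–Moritani-type) C–H dienylation in which the electrophilic divalent palladium carboxylate, kept mononuclear by the thioether–carboxylate ligand, palladates 1 at C-5 (the unhindered position ortho and para to two methoxy groups; pivalate-assisted concerted metalation–deprotonation); the arylpalladium then adds to a terminal CH2 of 2 to give a π-allylpalladium, and syn β-hydride elimination (or pivalate-assisted deprotonation) of the benzylic C–H releases the fully conjugated, thermodynamically preferred E-aryldiene and zerovalent palladium, which Ag2CO3 reoxidises; the quinone-free, weakly nucleophilic pivalate/carbonate medium is chosen to suppress carboxylate capture of the π-allyl and loss of 2 to a dienophile; the closest known reaction types are the Fujiwara–Moritani olefination of alkoxyarenes with acrylates or styrenes and the Heck arylation of conjugated dienes with aryl halides, whereas a catalytic, arene-limited C–H version ending at a 1-aryl-2,3-dialkyl-1,3-diene has not been shown.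

**Step 2**
Reactants: 3 1-[(1E)-2,3-dimethylbuta-1,3-dien-1-yl]-2,4,5-trimethoxybenzene; 4 2-methoxy-1,4-benzoquinone
Product: 5 rac-(4aR*,8R*,8aS*)-2-methoxy-6,7-dimethyl-8-(2,4,5-trimethoxyphenyl)-4a,5,8,8a-tetrahydronaphthalene-1,4-dione (cis-fused; H-4a, H-8 and H-8a on one face)
Conditions: 4 (1.2 equiv), PhMe, 90 °C, N2, dark, 24 h; evaporate and use crude
Reagents that add atoms: none
Why: Normal-demand Diels–Alder reaction in which the C-1 carbonyl of 4 (the one not deactivated by vinylogous-ester donation from OMe) controls, so the more nucleophilic CH2 terminus of the diene bonds to C-5 of 4 and the aryl-bearing carbon to C-6 ("ortho" orientation), placing the aryl peri to the carbonyl next to C–OMe; endo, suprafacial addition gives the cis-fused racemate, whose three stereocentres are erased in step 3.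

**Step 3**
Reactants: 5 rac-(4aR*,8R*,8aS*)-2-methoxy-6,7-dimethyl-8-(2,4,5-trimethoxyphenyl)-4a,5,8,8a-tetrahydronaphthalene-1,4-dione
Product: 8 2-methoxy-6,7-dimethyl-8-(2,4,5-trimethoxyphenyl)naphthalene-1,4-dione, via hydroquinone 6 (not isolated), via dihydronaphthoquinone 7 (not isolated)
Conditions: Et3N (0.2 equiv), CH2Cl2, rt, N2; evaporate; then DDQ (2.2 equiv), PhH, rt to 50 °C
Reagents that add atoms: none
Why: Base-catalysed enolisation of the ene-dione gives hydroquinone 6, DDQ oxidises it to quinone 7, and a second DDQ dehydrogenation (hydride abstraction from the doubly activated C-5/C-8 positions, then proton loss) aromatises ring B; no stereocentre remains and the biaryl axis forms as the racemate.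

**Compound list**
1 | 1,2,4-trimethoxybenzene | COc1ccc(OC)c(OC)c1 | starting material
2 | 2,3-dimethylbuta-1,3-diene | C=C(C)C(C)=C | starting material
3 | 1-[(1E)-2,3-dimethylbuta-1,3-dien-1-yl]-2,4,5-trimethoxybenzene | COc1cc(OC)c(OC)cc1/C=C(\C)C(C)=C | intermediate
4 | 2-methoxy-1,4-benzoquinone (2-methoxycyclohexa-2,5-diene-1,4-dione) | COC1=CC(=O)C=CC1=O | starting material
5 | rac-(4aR*,8R*,8aS*)-2-methoxy-6,7-dimethyl-8-(2,4,5-trimethoxyphenyl)-4a,5,8,8a-tetrahydronaphthalene-1,4-dione (racemic, one enantiomer drawn) | COC1=CC(=O)[C@@H]2CC(C)=C(C)[C@H](c3cc(OC)c(OC)cc3OC)[C@@H]2C1=O | intermediate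
6 | 2-methoxy-6,7-dimethyl-8-(2,4,5-trimethoxyphenyl)-5,8-dihydronaphthalene-1,4-diol (racemic at C-8) | COc1cc(O)c2CC(C)=C(C)C(c3cc(OC)c(OC)cc3OC)c2c1O | intermediate
7 | 2-methoxy-6,7-dimethyl-8-(2,4,5-trimethoxyphenyl)-5,8-dihydronaphthalene-1,4-dione (racemic at C-8) | COC1=CC(=O)C2=C(C1=O)C(c3cc(OC)c(OC)cc3OC)C(C)=C(C)C2 | intermediate
8 | 2-methoxy-6,7-dimethyl-8-(2,4,5-trimethoxyphenyl)naphthalene-1,4-dione | COC1=CC(=O)c2cc(C)c(C)c(-c3cc(OC)c(OC)cc3OC)c2C1=O | target

**Totals**
Total step count: 3. Longest linear sequence: 3 steps (1 → 3 → 5 → 8).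

**Steps most likely to fail** (the route has three steps, so all three are ranked)

First, step 1 (the proposed new C–H dienylation). Likely failures are carboxylate capture of the π-allyl, β-hydride loss from the methyl side giving the non-conjugated isomer, double arylation of the diene, or oxidative homocoupling of 1. The fallback uses known chemistry, sets out from 1 and comes back at 3. Vilsmeier–Haack formylation of 1 (POCl3, DMF, then aqueous NaOAc) gives 2,4,5-trimethoxybenzaldehyde F1. Acid-catalysed aldol condensation with butan-2-one (HCl gas, neat ketone, 0 °C to rt; acid directs condensation to the methylene carbon) gives (E)-3-methyl-4-(2,4,5-trimethoxyphenyl)but-3-en-2-one F2. Wittig methylenation (Ph3PCH3Br, KOtBu, THF, 0 °C to rt) then gives 3.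

Second, step 2 (Diels–Alder). The risk is that the twisted aryl group and the 2-methyl group erode the "ortho" preference, or that the hindered diene reacts slowly. The fallback replaces carbonyl-polarisation control by halogen control and sets out from 3, coming back at 7. Dakin oxidation of commercial 5-bromovanillin (H2O2, aqueous NaOH) gives 2-bromo-6-methoxybenzene-1,4-diol F3, which FeCl3 oxidises to 2-bromo-6-methoxy-1,4-benzoquinone F4. In F4 the bromine and the methoxy polarisation both send the nucleophilic CH2 terminus of 3 to the unhalogenated carbon. The cycloaddition (PhMe, 60 °C) gives 8a-bromo-2-methoxy-6,7-dimethyl-8-(2,4,5-trimethoxyphenyl)-4a,5,8,8a-tetrahydronaphthalene-1,4-dione F5, which loses HBr on stirring with NaHCO3 to give 7. Compound 7 is carried to 8 with one equivalent of DDQ as in step 3.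

Third, step 3 (oxidative aromatisation). The risk is that DDQ attacks the electron-rich trimethoxyphenyl ring or stops at 7. The fallback aromatises ring B by prototropy instead of hydride abstraction and sets out from 5, coming back at 8. Et3N converts 5 to 6, and Ag2O (1 equiv, CH2Cl2) gives 7. Catalytic DBU under N2 isomerises 7 (deprotonation at C-5/C-8, reprotonation on oxygen) to 2-methoxy-6,7-dimethyl-8-(2,4,5-trimethoxyphenyl)naphthalene-1,4-diol F6. This hydroquinone is oxidised to 8 by Ag2O or air.

**Further compounds**
F1 | step 1 | 2,4,5-trimethoxybenzaldehyde | COc1cc(OC)c(OC)cc1C=O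
F2 | step 1 | (E)-3-methyl-4-(2,4,5-trimethoxyphenyl)but-3-en-2-one | COc1cc(OC)c(OC)cc1/C=C(\C)C(C)=O
F3 | step 2 | 2-bromo-6-methoxybenzene-1,4-diol | COc1cc(O)cc(Br)c1O
F4 | step 2 | 2-bromo-6-methoxy-1,4-benzoquinone | COC1=CC(=O)C=C(Br)C1=O
F5 | step 2 | 8a-bromo-2-methoxy-6,7-dimethyl-8-(2,4,5-trimethoxyphenyl)-4a,5,8,8a-tetrahydronaphthalene-1,4-dione (racemic, cis-fused, aryl trans to Br; one enantiomer drawn) | COC1=CC(=O)[C@@H]2CC(C)=C(C)[C@H](c3cc(OC)c(OC)cc3OC)[C@]2(Br)C1=O
F6 | step 3 | 2-methoxy-6,7-dimethyl-8-(2,4,5-trimethoxyphenyl)naphthalene-1,4-diol | COc1cc(O)c2cc(C)c(C)c(-c3cc(OC)c(OC)cc3OC)c2c1O
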